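Do not wait for the late samples: the violet run holds 0.1% first product at 15.0 d. So choose a time to stop the flask.

| flask | substrate | reagent | remark | time |
|---|---|---|---|---|
| grey | 0.80 M (fed, over 30 h) | 0.60 M | run made earlier; the fed solution adds 1.0 times the starting volume |  |
| amber | 0.80 M (fed, over 30 h) | 0.90 M | run made earlier; the fed solution adds 1.0 times the starting volume |  |
| violet | 0.40 M (fed, over 30 h) | 1.2 M | run made earlier; the fed solution adds 1.0 times the starting volume |  |
| flask | 0.80 M (fed, over 30 h) | 1.20 M | the fed solution adds 1.0 times the starting volume | 15 d |

- grey (time / d: first product / %, substrate / %): 0.500: 5.0, 27.7; 1.67: 13.3, 50.3; 5.00: 14.8, 34.8; 15.0: 14.9, 33.3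
- amber (time / d: first product / %, substrate / %): 0.500: 4.0, 24.1; 1.67: 12.7, 38.2; 5.00: 13.3, 21.3; 15.0: 10.9, 16.6
- violet (time / d: first product / %, substrate / %): 0.500: 3.7, 21.4; 1.67: 13.0, 24.8; 5.00: 2.7, 1.4; 15.0: 0.1, 0

(each reading ± 1 percentage point)

1. time up to 15 d at which first product stands highest
2. the amount of first product, in percent of the substrate charged, at that time

Take first product as made from substrate with reagent and lost to reagent. Both rates then carry c(reagent), so on this assumption first product tops at one fixed c(substrate)/c(first product), at any reagent charge. The violet run's highest reading, at 1.67 d, gives 1.91: keep this as the crossover ratio, a selectivity factor read with a scatter of 1 percentage point on each reading. The amber run's highest reading stands at 1.60, and the grey run levels off at 2.23, so these two lie on either side of it.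

At 1.67 d the ratio is 3.78 in the grey run and 3.01 in the amber run. Reagent rises in equal steps from grey through amber to the flask, so continue the line to 2.23 for the flask. That is still above the crossover ratio of 1.91, so the flask's top comes later than 1.67 d. The violet run, with the same reagent charge, loses ratio at 0.391 /d, so plan to stop the flask at 2.07 d.

The forecast, which grants that “the model is only rough”, gives 14% at 2.3 d, later than this reckoning.

The flask tops at 12.8% at 1.89 d, earlier than planned.

    substrate + reagent → other mono adduct (k = 0.0639 /M/h)
    reagent + first product → double product (k = 0.0998 /M/h)
    substrate + reagent → first product (k = 0.0475 /M/h)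
    reagent + other mono adduct → double product (k = 0.0250 /M/h)
    2 substrate → homo dimer (k = 8.89 × 10⁻⁵ /M/h)
    substrate ⇌ dormant form (K = 0.270, k = 0.0450 /h)

At 2.36 d the flask still holds 12.5% first product. At its top it holds 26.9% substrate, a ratio of 2.10 against the 1.91 read from the violet run. A flask charged with 0.72 M reagent ends at 15.0 d with 0.0528% of its reagent left and a ratio of 1.84 beside the crossover ratio of 1.91, holding 13.8% first product against a best of 13.9%.

(The numbers in the tables are calculated on assumed constants; noise was put on by code.)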